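At one constant temperature, what you should watch is how soon each run slows down.

| flask | starting material | reagent | free catalyst | time |
|---|---|---|---|---|
| cedar | 0.400 M | 0.440 M | 0.00200 M |  |
| elm | 0.160 M | 0.200 M | 0.00200 M |  |
| larch | 1.20 M | 0.440 M | 0.00200 M |  |
| alder | 0.400 M | 0.440 M | 0.00200 M | 28 min |

| cedar run: time / min | cedar run: [target] / M | elm run: time / min | elm run: [target] / M | larch run: time / min | larch run: [target] / M |
|---|---|---|---|---|---|
| 0.80 | 0.012 | 0.80 | 0.009 | 0.80 | 0.013 |
| 2.4 | 0.030 | 2.4 | 0.016 | 2.4 | 0.044 |
| 4.6 | 0.050 | 4.6 | 0.036 | 4.6 | 0.072 |
| 7.3 | 0.063 | 7.3 | 0.032 | 7.3 | 0.094 |
| 10 | 0.064 | 10 | 0.036 | 10 | 0.111 |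
| 14 | 0.080 | 14 | 0.048 | 14 | 0.128 |

(readings scatter by 0.004 M)

1. apparent order in [starting material] of the starting rate, round the charge of the cedar run (the rate where two percent of its starting material have turned into target) (one fixed amount of target, the same in the runs compared)
2. apparent order in [reagent] of the starting rate, round the charge of the cedar run (the rate where two percent of its starting material have turned into target)
3. target in the alder run at 28 min, as a share of the starting material charged

- Overall: starting material + reagent -> target, with free catalyst as catalyst.
- Constant volume, constant temperature.
- Bound and free are read together.
- "The second partner" is reagent.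
- An order is taken over about fifteen percent of the charge, up and down.

Begin with the larch run, which has used the smallest share of its charge: its last reading is 10.7% of its starting material. Yet in the larch run c(target) climbs at 0.0155 M min⁻¹ early and at 0.00507 M min⁻¹ late, so the climb slows by a factor of 3.06.

My reckoning freezes the making rate as nearly constant and assumes that target is lost in proportion to c(target). The two slopes, whose midpoints lie 7.95 min apart, then give a reading of 7.11 min for the holding time, the time in which the climb of c(target) falls by a factor of e at a steady making rate.

The second time belongs to the charge. In the cedar run, the early rate is 0.0125 M min⁻¹, so c(starting material) divided by that rate gives a turnover time of 32.0 min, longer than the holding time.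

The alder run repeats the cedar charge, and I carry the larch holding time across to it. By 28 min, the alder run has gone 98.1% of the way to a quasi-steady state, where making balances loss. Its level is then rate times holding time, so its share of the charge is the ratio of the two times, 22.2%. I take this as an upper mark, since the making rate sinks as starting material is used.

The forecast gave 0.43, 0.25 and 25%, on the ground that “Rates fall far faster than depletion explains”.

The flask gives 0.45, 0.0082 and 17.7%.

    free catalyst + starting material → catalyst-substrate complex (88.80 M⁻¹ min⁻¹)
    catalyst-substrate complex + reagent → loaded catalyst (2130 M⁻¹ min⁻¹)
    loaded catalyst → target + free catalyst (23.76 min⁻¹)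
    2 starting material ⇌ idle substrate dimer, settled at all times (12.20 M⁻¹)
    target → decomposed product (0.1224 min⁻¹)

That share means 0.0709 M of target in the alder run at 28 min, less than the cedar reading of 0.080 M at 14 min. Divided by the holding time read from the larch run, 7.11 min, that amount puts the making rate in the alder run near 28 min at about 0.00998 M min⁻¹, less than the 0.013 M min⁻¹ of the cedar run, with the same charge, where two percent of its starting material have turned.

All runs were computed for an exercise; scatter was added.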